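**Retrosynthetic overview**
- Feature: ring C is a hexasubstituted benzene. C1 and C4 carry two different indol-3-yl groups, and C2, C3, C5 and C6 all carry oxygen. The para oxygen pair C2/C5 lies each time between an indolyl carbon and a methoxy carbon, which is the substituent order that ring expansion of a squarate-derived 4-alkenyl-4-hydroxycyclobutenone produces.
- Endgame: the target comes from O-debenzylation, removal of both N-TIPS groups and double O-methylation of the C2/C5 hydroquinone.
- Key disconnection: the C2–C3 bond of ring C, joining the former ketene carbon to the former vinyl CH(OMe). The hydroquinone arises by 4π opening and 6π closure of the cyclobutenone carbinol. Ring C is the only ring built; both indoles are bought.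
- The carbinol comes from 1,2-addition of an OMe-chelated 1-indolyl-2-methoxyvinyllithium to 3-methoxy-4-indolylcyclobutenedione. The vinyllithium derives from 5-benzyloxyindole and N,2-dimethoxy-N-methylacetamide via ketone, Z enol triflate and vinylstannane. The dione derives from dimethyl squarate and 3-lithio-5-methoxy-1-TIPS-indole.

Key step: step 8

Remark on geometry: the alkenyl group is carried with OMe cis to the carbinol carbon (Z), because only the vinyllithium with Li cis to, and chelated by, the methoxy oxygen resists anti elimination of LiOMe; the alkene geometry is erased when ring C aromatises.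
Remark on stereochemistry: the target has no stereocentre and its indolyl–ring C axes are taken as freely rotating; 6, 7, 14, 20, 21 and 23 are racemic.
Remark on numbering: N–H and O–H conjugate bases formed and consumed within one operation (steps 1, 3, 9, 10) count as part of the conditions and carry no number.

**Step 1**
Reactants: 1 5-methoxyindole
Product: 3 3-bromo-5-methoxy-1-(triisopropylsilyl)indole, via 5-methoxy-1-(triisopropylsilyl)indole 2 (not isolated)
Conditions: n-BuLi, THF, −78 → 0 °C; TIPSCl, 0 °C → rt; NBS, −78 °C → rt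
Reagents that add atoms: triisopropylsilyl chloride, CC(C)[Si](Cl)(C(C)C)C(C)C; N-bromosuccinimide, O=C1CCC(=O)N1Br
Why: N-deprotonation and N-silylation followed by electrophilic aromatic bromination in one flask, in which the bulky TIPS group screens C2 and C7 so that NBS attacks only the enamine-type C3.

**Step 2**
Reactants: 3 3-bromo-5-methoxy-1-(triisopropylsilyl)indole; 4 dimethyl squarate
Product: 8 3-methoxy-4-[5-methoxy-1-(triisopropylsilyl)indol-3-yl]cyclobut-3-ene-1,2-dione, via 3-lithioindole 5 (not isolated), via lithium alkoxide 6 (not isolated), via trifluoroacetate 7 (not isolated)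
Conditions: t-BuLi (2 equiv), THF, −78 °C; cannulate into 4, THF, −78 °C; TFAA, −78 °C; H2O, −78 °C → rt
Reagents that add atoms: water, O
Why: Bromine–lithium exchange gives a 3-lithioindole that N-TIPS holds at C3, its 1,2-addition to one of the two equivalent squarate carbonyls gives 6, and trifluoroacetylation makes the carbinol oxygen a leaving group so that water enters at the far methoxy-bearing allylic carbon (SN2′-type hydrolysis) and the hemiketal expels methanol, which is the established conversion of squarate esters into 3-aryl-4-alkoxycyclobutenediones and removes the racemic centre of 6 and 7.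

**Step 3**
Reactants: 9 5-(benzyloxy)indole
Product: 11 5-(benzyloxy)-3-bromo-1-(triisopropylsilyl)indole, via 5-(benzyloxy)-1-(triisopropylsilyl)indole 10 (not isolated)
Conditions: n-BuLi, THF, −78 → 0 °C; TIPSCl, 0 °C → rt; NBS, −78 °C → rt
Reagents that add atoms: triisopropylsilyl chloride, CC(C)[Si](Cl)(C(C)C)C(C)C; N-bromosuccinimide, O=C1CCC(=O)N1Br
Why: Same one-flask N-silylation and C3-selective electrophilic bromination as in step 1, with the benzyl ether inert and the low temperature keeping NBS away from C4 and C6 of the alkoxy-activated benzo ring.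

**Step 4**
Reactants: 11 5-(benzyloxy)-3-bromo-1-(triisopropylsilyl)indole; 12 N,2-dimethoxy-N-methylacetamide
Product: 15 1-[5-(benzyloxy)-1-(triisopropylsilyl)indol-3-yl]-2-methoxyethan-1-one, via 3-lithioindole 13 (not isolated), via tetrahedral lithium adduct 14 (not isolated)
Conditions: t-BuLi (2 equiv), THF, −78 °C; 12, −78 → 0 °C; H2O
Reagents that add atoms: none
Why: Weinreb ketone synthesis, in which the 3-lithioindole from bromine–lithium exchange adds only once because the five-membered lithium chelate 14 persists until the aqueous quench releases the ketone.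

**Step 5**
Reactants: 15 1-[5-(benzyloxy)-1-(triisopropylsilyl)indol-3-yl]-2-methoxyethan-1-one
Product: 17 (Z)-1-[5-(benzyloxy)-1-(triisopropylsilyl)indol-3-yl]-2-methoxyvinyl trifluoromethanesulfonate, via lithium enolate 16 (not isolated)
Conditions: LiHMDS, THF, −78 °C; PhNTf2, −78 → 0 °C
Reagents that add atoms: N-phenylbis(trifluoromethanesulfonimide), O=S(=O)(N(c1ccccc1)S(=O)(=O)C(F)(F)F)C(F)(F)F
Why: Enolisation and O-sulfonylation (enol triflate synthesis), in which CH2OMe is the only enolisable position and lithium chelation between the enolate and methoxy oxygens, reinforced by the preference of the bulky indolyl group to lie trans to OMe, gives the Z enolate 16 whose geometry PhNTf2 fixes.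

**Step 6**
Reactants: 17 (Z)-1-[5-(benzyloxy)-1-(triisopropylsilyl)indol-3-yl]-2-methoxyvinyl trifluoromethanesulfonate
Product: 18 (Z)-5-(benzyloxy)-3-[2-methoxy-1-(trimethylstannyl)vinyl]-1-(triisopropylsilyl)indole
Conditions: Me3SnSnMe3, Pd(PPh3)4 (5 mol%), LiCl, THF, 65 °C; Et3N-washed SiO2
Reagents that add atoms: hexamethylditin, C[Sn](C)(C)[Sn](C)(C)C
Why: Palladium-catalysed stannylation of an alkenyl triflate with a distannane (Stille-type coupling), in which oxidative addition to zerovalent palladium, chloride exchange, transmetalation and reductive elimination all run with retention, so tin ends up cis to OMe.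

**Step 7**
Reactants: 18 (Z)-5-(benzyloxy)-3-[2-methoxy-1-(trimethylstannyl)vinyl]-1-(triisopropylsilyl)indole; 8 3-methoxy-4-[5-methoxy-1-(triisopropylsilyl)indol-3-yl]cyclobut-3-ene-1,2-dione
Product: 21 racemic 4-hydroxy-3-methoxy-2-[5-methoxy-1-(triisopropylsilyl)indol-3-yl]-4-{(Z)-1-[5-(benzyloxy)-1-(triisopropylsilyl)indol-3-yl]-2-methoxyvinyl}cyclobut-2-en-1-one, via vinyllithium 19 (not isolated), via lithium alkoxide 20 (not isolated)
Conditions: MeLi (0.95 equiv), THF, −78 °C; 8, THF, −78 °C; H2O, −78 → 0 °C; Et3N-washed SiO2, used at once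
Reagents that add atoms: none
Why: Tin–lithium exchange with retention gives vinyllithium 19, protected from loss of LiOMe by the cis, chelated arrangement of Li and OMe, and its 1,2-addition goes to the carbonyl attached to the methoxy-bearing ring carbon because the other carbonyl is the deactivated vinylogous ester carbonyl (MeO–C=C–C=O) and is flanked by the bulky indolyl group; the new carbinol centre forms as a racemate and is lost in step 8.

**Step 8**
Reactants: 21 racemic 4-hydroxy-3-methoxy-2-[5-methoxy-1-(triisopropylsilyl)indol-3-yl]-4-{(Z)-1-[5-(benzyloxy)-1-(triisopropylsilyl)indol-3-yl]-2-methoxyvinyl}cyclobut-2-en-1-one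
Product: 24 3,6-dimethoxy-2-[5-methoxy-1-(triisopropylsilyl)indol-3-yl]-5-[5-(benzyloxy)-1-(triisopropylsilyl)indol-3-yl]benzene-1,4-diol, via dienylketene 22 (not isolated), via cyclohexadienone 23 (not isolated)
Conditions: PhMe (degassed), 110 °C, Ar, base-washed glassware; concentrated under Ar and carried on crude
Reagents that add atoms: none
Why: Heating cleaves the C1–C4 bond of the cyclobutenone in a conrotatory 4π electrocyclic opening to dienylketene 22, whose ketene carbon then bonds to the CH(OMe) terminus of the alkenyl group in a disrotatory 6π electrocyclisation that makes the single new ring C bond (between two neighbouring oxygen-bearing carbons) and closes ring C as cyclohexa-2,4-dienone 23, and enolisation of 23 gives hydroquinone 24. This is the thermal ring expansion of 4-alkenyl-4-hydroxycyclobutenones to hydroquinones (Moore rearrangement), a known reaction of squarate-derived carbinols. No stereocentre survives, since the racemic carbinol carbon becomes sp2 in the opening and the transient C(H)OMe centre of 23 is erased by tautomerisation. The selectivity needed is torquoselectivity, and the donor hydroxyl on C4 secures it by rotating outward, which swings the alkenyl group inward within reach of the ketene, whereas inward rotation of OH would end in lactonisation. The Z enol ether places its methoxy group on the inner side of the closing terminus, which should be tolerated because the partner terminus is an sp ketene carbon with no inward substituent, in line with the ready thermal closure of terminally disubstituted dienylketenes to 6,6-disubstituted cyclohexadienones. The para relation of the two indolyl groups is not decided here but was fixed by the site of addition in step 7, and oxygen is excluded because 24 is an electron-rich hydroquinone.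

**Step 9**
Reactants: 24 3,6-dimethoxy-2-[5-methoxy-1-(triisopropylsilyl)indol-3-yl]-5-[5-(benzyloxy)-1-(triisopropylsilyl)indol-3-yl]benzene-1,4-diol
Product: 25 5-(benzyloxy)-3-{2,3,5,6-tetramethoxy-4-[5-methoxy-1-(triisopropylsilyl)indol-3-yl]phenyl}-1-(triisopropylsilyl)indole
Conditions: NaH, MeI, THF–DMF, 0 °C → rt, Ar
Reagents that add atoms: iodomethane, CI
Why: Double Williamson ether synthesis, in which both phenols are deprotonated irreversibly and methylated by SN2 attack on MeI while the indole nitrogens stay blocked by TIPS, so that N-methylation cannot occur.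

**Step 10**
Reactants: 25 5-(benzyloxy)-3-{2,3,5,6-tetramethoxy-4-[5-methoxy-1-(triisopropylsilyl)indol-3-yl]phenyl}-1-(triisopropylsilyl)indole
Product: 26 5-(benzyloxy)-3-[2,3,5,6-tetramethoxy-4-(5-methoxy-1H-indol-3-yl)phenyl]-1H-indole
Conditions: TBAF, THF, 0 °C → rt; H2O
Reagents that add atoms: none
Why: Fluoride-induced N-desilylation, in which fluoride attacks silicon and expels the stabilised indolide that water protonates, with aryl methyl and benzyl ethers inert.

**Step 11**
Reactants: 26 5-(benzyloxy)-3-[2,3,5,6-tetramethoxy-4-(5-methoxy-1H-indol-3-yl)phenyl]-1H-indole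
Product: 27 3-[2,3,5,6-tetramethoxy-4-(5-methoxy-1H-indol-3-yl)phenyl]-1H-indol-5-ol (CNP0244913.0)
Conditions: H2 (1 atm), Pd/C (10 wt% Pd on carbon), EtOAc–MeOH, rt
Reagents that add atoms: none
Why: Catalytic hydrogenolysis of the benzylic C–O bond under neutral conditions leaves the indole rings and methyl ethers untouched and frees the oxidation-prone 5-hydroxyindole only in the last step.

**Compound list**
1 | 5-methoxyindole | COc1ccc2[nH]ccc2c1 | starting material
2 | 5-methoxy-1-(triisopropylsilyl)indole | COc1ccc2c(ccn2[Si](C(C)C)(C(C)C)C(C)C)c1 | intermediate (not isolated)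
3 | 3-bromo-5-methoxy-1-(triisopropylsilyl)indole | COc1ccc2c(c1)c(Br)cn2[Si](C(C)C)(C(C)C)C(C)C | intermediate
4 | dimethyl squarate | COC1=C(OC)C(=O)C1=O | starting material
5 | 3-lithio-5-methoxy-1-(triisopropylsilyl)indole | COc1ccc2c(c1)c([Li])cn2[Si](C(C)C)(C(C)C)C(C)C | intermediate (not isolated)
6 | racemic lithium alkoxide of 4-hydroxy-2,3-dimethoxy-4-[5-methoxy-1-(triisopropylsilyl)indol-3-yl]cyclobut-2-en-1-one | COC1=C(OC)C(O[Li])(c2cn([Si](C(C)C)(C(C)C)C(C)C)c3ccc(OC)cc23)C1=O | intermediate (not isolated)
7 | racemic 2,3-dimethoxy-1-[5-methoxy-1-(triisopropylsilyl)indol-3-yl]-4-oxocyclobut-2-en-1-yl trifluoroacetate | COC1=C(OC)C(OC(=O)C(F)(F)F)(c2cn([Si](C(C)C)(C(C)C)C(C)C)c3ccc(OC)cc23)C1=O | intermediate (not isolated)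
8 | 3-methoxy-4-[5-methoxy-1-(triisopropylsilyl)indol-3-yl]cyclobut-3-ene-1,2-dione | COC1=C(c2cn([Si](C(C)C)(C(C)C)C(C)C)c3ccc(OC)cc23)C(=O)C1=O | intermediate
9 | 5-(benzyloxy)indole | C(Oc1ccc2[nH]ccc2c1)c1ccccc1 | starting material
10 | 5-(benzyloxy)-1-(triisopropylsilyl)indole | C(Oc1ccc2c(ccn2[Si](C(C)C)(C(C)C)C(C)C)c1)c1ccccc1 | intermediate (not isolated)
11 | 5-(benzyloxy)-3-bromo-1-(triisopropylsilyl)indole | Brc1cn([Si](C(C)C)(C(C)C)C(C)C)c2ccc(OCc3ccccc3)cc12 | intermediate
12 | N,2-dimethoxy-N-methylacetamide | COCC(=O)N(C)OC | starting material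
13 | 5-(benzyloxy)-3-lithio-1-(triisopropylsilyl)indole | [Li]c1cn([Si](C(C)C)(C(C)C)C(C)C)c2ccc(OCc3ccccc3)cc12 | intermediate (not isolated)
14 | racemic tetrahedral lithium adduct of 13 and 12 | COCC(O[Li])(N(C)OC)c1cn([Si](C(C)C)(C(C)C)C(C)C)c2ccc(OCc3ccccc3)cc12 | intermediate (not isolated)
15 | 1-[5-(benzyloxy)-1-(triisopropylsilyl)indol-3-yl]-2-methoxyethan-1-one | COCC(=O)c1cn([Si](C(C)C)(C(C)C)C(C)C)c2ccc(OCc3ccccc3)cc12 | intermediate
16 | (Z)-lithium enolate of 15 (OLi cis to OMe) | CO/C=C(\O[Li])c1cn([Si](C(C)C)(C(C)C)C(C)C)c2ccc(OCc3ccccc3)cc12 | intermediate (not isolated)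
17 | (Z)-1-[5-(benzyloxy)-1-(triisopropylsilyl)indol-3-yl]-2-methoxyvinyl trifluoromethanesulfonate | CO/C=C(\OS(=O)(=O)C(F)(F)F)c1cn([Si](C(C)C)(C(C)C)C(C)C)c2ccc(OCc3ccccc3)cc12 | intermediate
18 | (Z)-5-(benzyloxy)-3-[2-methoxy-1-(trimethylstannyl)vinyl]-1-(triisopropylsilyl)indole | CO/C=C(\[Sn](C)(C)C)c1cn([Si](C(C)C)(C(C)C)C(C)C)c2ccc(OCc3ccccc3)cc12 | intermediate
19 | {1-[5-(benzyloxy)-1-(triisopropylsilyl)indol-3-yl]-2-methoxyvinyl}lithium, Li cis to OMe | CO/C=C(\[Li])c1cn([Si](C(C)C)(C(C)C)C(C)C)c2ccc(OCc3ccccc3)cc12 | intermediate (not isolated)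
20 | racemic lithium alkoxide of 21 | COc1ccc2c(c1)c(C1=C(OC)C(O[Li])(/C(=C\OC)c3cn([Si](C(C)C)(C(C)C)C(C)C)c4ccc(OCc5ccccc5)cc34)C1=O)cn2[Si](C(C)C)(C(C)C)C(C)C | intermediate (not isolated)
21 | racemic 4-hydroxy-3-methoxy-2-[5-methoxy-1-(triisopropylsilyl)indol-3-yl]-4-{(Z)-1-[5-(benzyloxy)-1-(triisopropylsilyl)indol-3-yl]-2-methoxyvinyl}cyclobut-2-en-1-one | COc1ccc2c(c1)c(C1=C(OC)C(O)(/C(=C\OC)c3cn([Si](C(C)C)(C(C)C)C(C)C)c4ccc(OCc5ccccc5)cc34)C1=O)cn2[Si](C(C)C)(C(C)C)C(C)C | intermediate
22 | dienylketene from 21 (OH trans to the ketene branch, alkenyl cis to it, terminal OMe cis to the enol carbon) | O=C=C(c1cn([Si](C(C)C)(C(C)C)C(C)C)c2ccc(OC)cc12)/C(OC)=C(/O)\C(c1cn([Si](C(C)C)(C(C)C)C(C)C)c2ccc(OCc3ccccc3)cc12)=C/OC | intermediate (not isolated)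
23 | racemic 4-hydroxy-3,6-dimethoxy-2-[5-methoxy-1-(triisopropylsilyl)indol-3-yl]-5-[5-(benzyloxy)-1-(triisopropylsilyl)indol-3-yl]cyclohexa-2,4-dien-1-one | COC1C(=O)C(c2cn([Si](C(C)C)(C(C)C)C(C)C)c3ccc(OC)cc23)=C(OC)C(O)=C1c1cn([Si](C(C)C)(C(C)C)C(C)C)c2ccc(OCc3ccccc3)cc12 | intermediate (not isolated)
24 | 3,6-dimethoxy-2-[5-methoxy-1-(triisopropylsilyl)indol-3-yl]-5-[5-(benzyloxy)-1-(triisopropylsilyl)indol-3-yl]benzene-1,4-diol | Oc1c(-c2cn([Si](C(C)C)(C(C)C)C(C)C)c3ccc(OC)cc23)c(OC)c(O)c(-c2cn([Si](C(C)C)(C(C)C)C(C)C)c3ccc(OCc4ccccc4)cc23)c1OC | intermediate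
25 | 5-(benzyloxy)-3-{2,3,5,6-tetramethoxy-4-[5-methoxy-1-(triisopropylsilyl)indol-3-yl]phenyl}-1-(triisopropylsilyl)indole | COc1c(-c2cn([Si](C(C)C)(C(C)C)C(C)C)c3ccc(OC)cc23)c(OC)c(OC)c(-c2cn([Si](C(C)C)(C(C)C)C(C)C)c3ccc(OCc4ccccc4)cc23)c1OC | intermediate
26 | 5-(benzyloxy)-3-[2,3,5,6-tetramethoxy-4-(5-methoxy-1H-indol-3-yl)phenyl]-1H-indole | COc1ccc2[nH]cc(-c3c(OC)c(OC)c(-c4c[nH]c5ccc(OCc6ccccc6)cc45)c(OC)c3OC)c2c1 | intermediate
27 | 3-[2,3,5,6-tetramethoxy-4-(5-methoxy-1H-indol-3-yl)phenyl]-1H-indol-5-ol (CNP0244913.0) | COc1ccc2[nH]cc(-c3c(OC)c(OC)c(-c4c[nH]c5ccc(O)cc45)c(OC)c3OC)c2c1 | target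

**Step count:** 11 steps in total. The longest linear sequence is 9 steps (steps 3 to 11, from 9).

**Steps most likely to fail**

Step 8.
- What may go wrong: the allylic carbinol, activated by the enol ether, may ionise before the ring opens. The hydroxyl may rotate inward and the ketene may then lactonise. Closure may be slow because the methoxy group points inward. The product may oxidise in air during handling.
- Fallback: the substrate of the ring expansion is changed, not its conditions. It sets out from lithium alkoxide 20, which is quenched at −78 °C with MeOTf instead of water to give the carbinol methyl ether F1.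
- Heating this in degassed toluene runs the same 4π/6π sequence, since a methoxy group also rotates outward. It should give the trimethoxyphenol F2, which has no free carbinol OH to lactonise on the way and cannot be oxidised to a quinone.
- Methylation of its single phenol (NaH, MeI) brings the route back at 25.

Step 7.
- What may go wrong: the α-aryl vinyl anion may invert to the isomer with Li anti to OMe and then lose lithium methoxide. Attack may compete at the carbonyl next to the indolyl-bearing carbon, because the indole nitrogen also feeds electron density into the intended carbonyl. The product may ionise at the allylic position under acid on work-up.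
- Fallback: the squarate assembly is left and ring C is taken from a preformed quinone by two successive acid-promoted conjugate additions of the free indoles. It sets out from 1 and 9.
- Compound 1 adds through C3 to purchased 2,5-dichloro-1,4-benzoquinone (HCl, THF), and DDQ reoxidises in the same flask to the monoindolyl dichloroquinone F3.
- Compound 9 adds to the one remaining quinone C–H (AcOH–HCl, then DDQ) to give the bisindolyl dichloroquinone F4.
- NaOMe in MeOH–THF replaces both chlorines by addition–elimination to give the bisindolyl dimethoxyquinone F5.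
- Na2S2O4 in aqueous THF reduces it to the N-unprotected hydroquinone F6.
- Me2SO4 with K2CO3 in acetone under argon methylates the two phenols but not the far less acidic indole N–H. The route comes back at 26.

Step 6.
- What may go wrong: the triflate may homocouple with newly formed stannane. The electron-rich β-stannyl enol ether may undergo protodestannylation during purification.
- Fallback: the same vinyllithium is reached from a vinyl bromide made by olefination and bromination. It sets out from 11.
- Bromine–lithium exchange (t-BuLi, via 13) and a DMF quench give the N-TIPS aldehyde F7.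
- Wittig reaction with Ph3P=CHOMe, from (methoxymethyl)triphenylphosphonium chloride and NaHMDS, gives the methyl enol ether F8 as an E/Z mixture.
- Br2 in CH2Cl2 at −78 °C gives the vicinal dibromide F9, from which DBU in the same flask removes HBr through the oxocarbenium ion.
- The isomer with Br cis to OMe, the Z vinyl bromide F10, is separated by chromatography on Et3N-washed silica.
- t-BuLi (2 equiv, THF, −78 °C) converts it with retention into 19, where the route is rejoined.

**Further compounds**
F1 | step 8 | carbinol methyl ether: racemic 3,4-dimethoxy-2-[5-methoxy-1-(triisopropylsilyl)indol-3-yl]-4-{(Z)-1-[5-(benzyloxy)-1-(triisopropylsilyl)indol-3-yl]-2-methoxyvinyl}cyclobut-2-en-1-one | COc1ccc2c(c1)c(C1=C(OC)C(OC)(/C(=C\OC)c3cn([Si](C(C)C)(C(C)C)C(C)C)c4ccc(OCc5ccccc5)cc34)C1=O)cn2[Si](C(C)C)(C(C)C)C(C)C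
F2 | step 8 | trimethoxyphenol: 3,4,6-trimethoxy-2-[5-methoxy-1-(triisopropylsilyl)indol-3-yl]-5-[5-(benzyloxy)-1-(triisopropylsilyl)indol-3-yl]phenol | Oc1c(-c2cn([Si](C(C)C)(C(C)C)C(C)C)c3ccc(OC)cc23)c(OC)c(OC)c(-c2cn([Si](C(C)C)(C(C)C)C(C)C)c3ccc(OCc4ccccc4)cc23)c1OC
F3 | step 7 | monoindolyl dichloroquinone: 2,5-dichloro-3-(5-methoxy-1H-indol-3-yl)-1,4-benzoquinone | COc1ccc2[nH]cc(C3=C(Cl)C(=O)C=C(Cl)C3=O)c2c1
F4 | step 7 | bisindolyl dichloroquinone: 2,5-dichloro-3-(5-methoxy-1H-indol-3-yl)-6-[5-(benzyloxy)-1H-indol-3-yl]-1,4-benzoquinone | COc1ccc2[nH]cc(C3=C(Cl)C(=O)C(c4c[nH]c5ccc(OCc6ccccc6)cc45)=C(Cl)C3=O)c2c1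
F5 | step 7 | bisindolyl dimethoxyquinone: 2,5-dimethoxy-3-(5-methoxy-1H-indol-3-yl)-6-[5-(benzyloxy)-1H-indol-3-yl]-1,4-benzoquinone | COc1ccc2[nH]cc(C3=C(OC)C(=O)C(c4c[nH]c5ccc(OCc6ccccc6)cc45)=C(OC)C3=O)c2c1
F6 | step 7 | N-unprotected hydroquinone: 3,6-dimethoxy-2-(5-methoxy-1H-indol-3-yl)-5-[5-(benzyloxy)-1H-indol-3-yl]benzene-1,4-diol | COc1ccc2[nH]cc(-c3c(OC)c(O)c(-c4c[nH]c5ccc(OCc6ccccc6)cc45)c(OC)c3O)c2c1
F7 | step 6 | N-TIPS aldehyde: 5-(benzyloxy)-1-(triisopropylsilyl)indole-3-carboxaldehyde | O=Cc1cn([Si](C(C)C)(C(C)C)C(C)C)c2ccc(OCc3ccccc3)cc12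
F8 | step 6 | methyl enol ether: 5-(benzyloxy)-3-(2-methoxyvinyl)-1-(triisopropylsilyl)indole, E/Z mixture | COC=Cc1cn([Si](C(C)C)(C(C)C)C(C)C)c2ccc(OCc3ccccc3)cc12
F9 | step 6 | vicinal dibromide: 5-(benzyloxy)-3-(1,2-dibromo-2-methoxyethyl)-1-(triisopropylsilyl)indole, diastereomer mixture | COC(Br)C(Br)c1cn([Si](C(C)C)(C(C)C)C(C)C)c2ccc(OCc3ccccc3)cc12
F10 | step 6 | Z vinyl bromide: (Z)-5-(benzyloxy)-3-(1-bromo-2-methoxyvinyl)-1-(triisopropylsilyl)indole | CO/C=C(\Br)c1cn([Si](C(C)C)(C(C)C)C(C)C)c2ccc(OCc3ccccc3)cc12
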